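## The problem

1. Target 20 is a C20 caryophyllene-type diterpenoid. Ring A is a cyclobutane (C1, C9, C10, C11), trans-fused through C1–C9 to the nine-membered ring B (C1 to C9). Ring B carries a trisubstituted trans-epoxide (ring C, C4–C5) and an exocyclic methylene on C8, and the quaternary C11 bears a methyl group and ring D, a 3,6-dihydro-1,2-dioxin-3-ol (C12(OH)–C13=C14–C15(Me)(CH2OAc)–O–O).
2. There are seven stereocentres. C1 and C9 fix the conformations of ring B and so the face on which C4=C5 is epoxidized. C12 is a hemiketal that settles thermodynamically once C15 exists. C15 is cut off from every other centre by the quaternary C11 and the sp2 carbons C13 and C14, so nothing in the molecule can control it.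
3. The O–O bond tolerates no reductant, phosphine, low-valent metal or strong base, and the strained epoxide and its E-cyclononene precursor rearrange with acid. The peroxide must therefore be made last, and the epoxide after all hydride and Lewis-acid steps.
4. The hard carbocyclic problem is ring B, a medium ring with an E double bond fused to a four-membered ring.
5. The enabling feature is that C10–C9–C8(=CH2)–C7–C6–C5–C4(Me)–C3–C2–C1–C11(Me)–C12–C13–C14–C15(Me)–C16 is an unbroken head-to-tail tetraprenyl chain. Bonds C10–C11 and C9–C1 are the two bonds by which a caryophyllene-type class 1 terpene cyclase folds the first eleven chain carbons into rings A and B. The methylene on C8 is the deprotonated methyl of the first isoprene unit, and the fourth unit is ring D.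
6. C12 is a methylene next to a quaternary carbon. Once the bicycle exists no reagent can tell it from the allylic C7, so its oxygen has to be in the chain before cyclization.

## Retrosynthesis

**Ring D (20 ⇒ 18).** The hemiketal C12–O bond is opened and the C13=C14 geometry inverted, giving the E-γ-hydroperoxy enone 18 by way of its Z isomer 19. A [4+2] addition of singlet oxygen to a 12,14-diene would leave C12 one oxidation level too low and would need an s-cis diene with a fully substituted terminus. The open form removes a ring and the C12 stereocentre. The forward step must isomerize E to Z without harming the peroxide, and C12 is then set by ring–chain equilibrium.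

**C15–O (18 ⇒ 17).** The tertiary allylic hydroperoxide comes from a singlet-oxygen ene reaction of the β,γ-unsaturated ketone 17, which moves the double bond from C14=C15 to C13=C14. This is the one neutral way to such a hydroperoxide next to an acid-sensitive epoxide, and the C12 ketone steers hydrogen abstraction to C13. The price is that C15 is formed without control.

**Ketone and epoxide (17 ⇒ 16 ⇒ 15).** The ketone comes from carbinol 16 and the epoxide from the ring alkene of 15. Epoxidation must precede the photooxygenation, because singlet oxygen would attack the strained alkene first, and must follow the hydride step. It has to be chemoselective for the ring alkene and face-selective, as for β-caryophyllene.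

**Acetate and alcohol (15 ⇒ 14 ⇒ 13).** The allylic acetate comes from diol 14 and this from the conjugated ester 13. Nothing is demanded except selection of a primary over a hindered secondary hydroxyl.

**Rings A and B (13 ⇒ 12).** Cutting C10–C11 and C9–C1 unfolds both rings and removes three stereocentres, leaving the acyclic diphosphate 12. Cuts that build ring A alone leave ring B for a later macrocyclization; here ring B closes as a consequence of ring A. Cyclizing unmodified geranylgeranyl diphosphate would give a hydrocarbon whose C12 cannot be oxidized selectively, so 12 carries the C12 hydroxyl and C16 as an ester. The ester also makes the 14,15-double bond non-nucleophilic. The forward step asks a cyclase to accept this analogue and to fold it in the (1S,9R) sense.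

**Diphosphate (12 ⇒ 10 ⇒ 8 ⇒ 7).** The diphosphate comes from allylic chloride 10 and diphosphate salt 11, the chloride from diol 8 through mesylate 9, and 8 from acetate 7. The only demand is selection of the primary allylic hydroxyl over the C12 carbinol.

**C12–C13 (7 ⇒ 3 + 6).** A vinylogous aldol disconnection gives aldehyde 3 and silyl dienolate 6. It installs the C12 oxygen, the E-14,15-double bond and C16 at the ester level in one step. A prenyl-metal addition would attack through its substituted terminus and give the branched isomer.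

**Building blocks (3 ⇒ 1; 6 ⇒ 4).** Aldehyde 3 comes from commercial farnesyl acetate 1 by terminal allylic oxidation through alcohol 2, and 6 from methyl tiglate 4 through its lithium dienolate 5.

## Roads not taken

**Alternative 1:** Ring A by Wolff contraction.
- **Cut:** the C9–C10 bond, traced back to a five-membered ring.
- **Forward step:** irradiation of diazoketone A2 in methanol shifts C10 to the carbene carbon; methanol traps the ketene as cyclobutane ester A1 and NaOMe equilibrates the ester to trans.
- **Merits:** the contraction is dependable for strained rings, the quaternary C11 is set on the easier cyclopentanone, and the trans relationship at C1/C9 is thermodynamic. In A1 C12 already stands at the aldehyde level as its acetal, which is better than anything a cyclization of a hydrocarbon chain offers.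
- **Weak points:** A1 holds only ring A. Ring B, with its E-trisubstituted alkene, must still be closed from the alkyne and ester arms, absolute configuration must be brought in separately, and the sequence is long.
- **Comparison:** every step can be run today without protein work, and the C12 oxidation is superior. The chosen plan must carry oxygen through an enzyme to match it. What it sets against this is that step 7 makes both rings and three stereocentres at once.

**Alternative 2:** Asymmetric cyclopropanol expansion.
- **Cut:** the C10–C11 bond.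
- **Forward step:** Pd2(dba)3 (zerovalent palladium) with a chiral bisphosphine ionizes allylic carbonate A4, and a cyclopropane bond migrates to the methyl-bearing allyl terminus to give cyclobutanone A3.
- **Merits:** a small-molecule catalyst sets the quaternary C11 in absolute terms from an achiral precursor, and the vinyl group is a handle for C12 oxygenation. In catalyst availability and in C12 it is ahead of the chosen plan.
- **Weak points:** A3 has seven of the twenty carbons. C1 and C9 must be set against a quaternary centre whose methyl and vinyl groups differ little in size, the cyclobutanone is prone to ring opening, and ring B remains unsolved.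
- **Comparison:** the chosen plan depends on finding or engineering a cyclase, but it spends its key step on the whole bicycle instead of one stereocentre.

**Alternative 3:** Nitrogen deletion from a pyrrolidine.
- **Cut:** the C1–C11 bond.
- **Forward step:** PhI(OAc)2 and ammonium carbamate in trifluoroethanol convert pyrrolidine A6 into a 1,1-diazene; loss of N2 and collapse of the 1,4-biradical give cyclobutane A5 with C1 and C9 retained.
- **Merits:** A6 is open to catalytic asymmetric dipolar cycloaddition, so C1 and C9 are set predictably, and C12 arrives as an ester carbon.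
- **Weak points:** the biradical can fragment to two alkenes, the geminal esters must be told apart to create C11, the acetyl-bearing C9 can epimerize, and ring B is again left for later.
- **Comparison:** in predictability of C1/C9 and in C12 oxidation level it is at least as good as the chosen plan. The chosen plan answers with convergence: C11 comes from the 10E geometry and ring B needs no separate closure.

Key step: step 7

Remark on numbering: ring and side-chain carbons carry the target numbers C1–C16 throughout. In acyclic compounds "chain C1" is the carbon that bears acetate, chloride or diphosphate (target C10), and chain C12–C16 are target C12–C16.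

Assumption on the enzyme: a class 1 cyclase that folds a C20 chain in the caryophyllene manner with the (1S,9R) sense and accepts analogue 12 is taken to be obtainable by genome mining or active-site engineering.

Assumption on C12: the hemiketal carbon equilibrates through 19, and the target is taken to be the favoured anomer (hydroxyl pseudoaxial, cis to the acetoxymethyl group).

Remark on the carbinol: 7–10 and 12 are racemic at C12 and 13–16 are carried as C12 epimers; step 11 removes this centre.

## Route

Step 1
Reactants: 1 (2E,6E)-farnesyl acetate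
Product: 3 (2E,6E,10E)-3,7,11-trimethyl-12-oxododeca-2,6,10-trien-1-yl acetate, via allylic alcohol 2 (not isolated)
Conditions: SeO2 (cat.), t-BuOOH, salicylic acid (cat.), CH2Cl2, 0 °C to rt; crude product, MnO2, CH2Cl2, rt
Reagents that add atoms: tert-butyl hydroperoxide, CC(C)(C)OO (oxygen atom, relayed by the catalyst SeO2, O=[Se]=O)
Why: Riley-type allylic oxidation (ene reaction with SeO2, then [2,3]-sigmatropic shift) picks the E-methyl of the terminal trisubstituted alkene, the most accessible allylic position of the chain; MnO2 oxidizes only the allylic alcohol 2, so alcohol and any aldehyde already present converge on E-enal 3.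

Step 2
Reactants: 4 methyl tiglate
Product: 6 tert-butyl[(1-methoxy-2-methylbuta-1,3-dien-1-yl)oxy]dimethylsilane, via lithium dienolate 5 (not isolated)
Conditions: LiN(i-Pr)2, DMPU, THF, –78 °C; then t-BuMe2SiCl, –78 °C to rt
Reagents that add atoms: tert-butyldimethylsilyl chloride, CC(C)(C)[Si](C)(C)Cl
Why: The amide base removes a γ-proton (the α-carbon is fully substituted) and the silyl chloride traps the extended enolate 5 on oxygen, the standard preparation of vinylogous silyl ketene acetals; the ketene acetal geometry is immaterial.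

Step 3
Reactants: 3 (2E,6E,10E)-3,7,11-trimethyl-12-oxododeca-2,6,10-trien-1-yl acetate; 6 tert-butyl[(1-methoxy-2-methylbuta-1,3-dien-1-yl)oxy]dimethylsilane
Product: 7 methyl (2E,6E,10E,14E)-16-acetoxy-5-hydroxy-2,6,10,14-tetramethylhexadeca-2,6,10,14-tetraenoate (carbinol = chain C12, racemic)
Conditions: B(C6F5)3 (cat.), i-PrOH, Et2O, –78 °C
Reagents that add atoms: none
Why: Vinylogous Mukaiyama aldol reaction: the borane-activated aldehyde is attacked in a 1,2-sense by the unhindered terminal carbon of 6, which forms C12–C13 and returns the conjugated E-enoate; i-PrOH takes up the silyl group and frees the carbinol, whose configuration is erased in step 11.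

Step 4
Reactants: 7 methyl (2E,6E,10E,14E)-16-acetoxy-5-hydroxy-2,6,10,14-tetramethylhexadeca-2,6,10,14-tetraenoate
Product: 8 methyl (2E,6E,10E,14E)-5,16-dihydroxy-2,6,10,14-tetramethylhexadeca-2,6,10,14-tetraenoate
Conditions: K2CO3 (cat.), MeOH, 0 °C
Reagents that add atoms: none
Why: Base-catalysed transesterification removes the unhindered primary allylic acetate; the methyl enoate is degenerate towards methoxide and the δ-hydroxy E-enoate cannot lactonize.

Step 5
Reactants: 8 methyl (2E,6E,10E,14E)-5,16-dihydroxy-2,6,10,14-tetramethylhexadeca-2,6,10,14-tetraenoate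
Product: 10 methyl (2E,6E,10E,14E)-16-chloro-5-hydroxy-2,6,10,14-tetramethylhexadeca-2,6,10,14-tetraenoate, via allylic mesylate 9 (not isolated)
Conditions: MsCl (1.05 equiv), 2,4,6-collidine, LiCl, DMF, –40 to 0 °C
Reagents that add atoms: lithium chloride, [Li+].[Cl-]
Why: Sulfonylation at low temperature should take the primary allylic hydroxyl in preference to the secondary C12 carbinol, which is flanked by a trisubstituted alkene carbon; chloride then displaces mesylate 9 by SN2 without allylic transposition, the standard one-pot chlorination of prenyl alcohols.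

Step 6
Reactants: 10 methyl (2E,6E,10E,14E)-16-chloro-5-hydroxy-2,6,10,14-tetramethylhexadeca-2,6,10,14-tetraenoate; 11 tris(tetrabutylammonium) hydrogen diphosphate
Product: 12 methyl (2E,6E,10E,14E)-16-(diphosphooxy)-5-hydroxy-2,6,10,14-tetramethylhexadeca-2,6,10,14-tetraenoate (12-hydroxygeranylgeranyl diphosphate with C16 as methyl ester; handled as its ammonium salt)
Conditions: MeCN, rt; then cation exchange (NH4+ form), aq NH4HCO3
Reagents that add atoms: none
Why: SN2 displacement of a primary allylic chloride by the diphosphate trianion is the standard route to prenyl diphosphates; the free hydroxyl and the ester are inert, and cation exchange gives the water-soluble salt.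

Step 7
Reactants: 12 methyl (2E,6E,10E,14E)-16-(diphosphooxy)-5-hydroxy-2,6,10,14-tetramethylhexadeca-2,6,10,14-tetraenoate
Product: 13 methyl (2E)-5-[(1S,4E,9R,11S)-4,11-dimethyl-8-methylidenebicyclo[7.2.0]undec-4-en-11-yl]-5-hydroxy-2-methylpent-2-enoate (C12 epimers)
Conditions: recombinant class 1 diterpene cyclase (caryophyllene-type fold, 1S,9R sense), MgCl2, HEPES buffer pH 7.5, 30 °C, EtOAc–hexane overlay
Reagents that add atoms: none
Why: Class 1 terpene synthase cyclization: divalent magnesium on the diphosphate triggers ionization to the allyl cation, the 10,11-double bond captures chain C1 through its more substituted carbon (11-endo closure of an eleven-membered ring, forming target C10–C11), and the 2,3-double bond then closes across that ring onto the secondary cation (transannular 4-exo closure of ring A, forming C9–C1 and thereby completing ring B as a nine-membered ring), after which the tertiary C8 cation loses a methyl proton to give the exocyclic methylene. The closest known reaction is the conversion of farnesyl diphosphate into β-caryophyllene by sesquiterpene cyclases, and hydroxylated farnesyl diphosphates, including the 12-hydroxy compound oxygenated at the same place relative to the reacting alkene, are turned over by class 1 cyclases. C1 and C11 are tied together by the substrate: both new bonds end in the same four-membered ring and so add to one face of the 10E double bond, which puts C12 cis to H1 and the methyl cis to C2. The trans ring fusion (C9 against C1) and the absolute (1S,9R,11S) sense come from the fold imposed by the active site, since 12 is achiral apart from the carbinol; the E ring alkene is the untouched 6E double bond. The step needs the cyclobutane closure to outrun deprotonation to a humulene-type macrocycle, capture by water and interception of the cations by the C12 hydroxyl, and this rests on the enzyme. The substrate helps in one respect: the 14,15-double bond is conjugated to the ester and not nucleophilic, so the tail cannot enter the cascade. Either carbinol epimer of 13 is acceptable because step 11 merges them.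

Step 8
Reactants: 13 methyl (2E)-5-[(1S,4E,9R,11S)-4,11-dimethyl-8-methylidenebicyclo[7.2.0]undec-4-en-11-yl]-5-hydroxy-2-methylpent-2-enoate
Product: 14 (2E)-5-[(1S,4E,9R,11S)-4,11-dimethyl-8-methylidenebicyclo[7.2.0]undec-4-en-11-yl]-2-methylpent-2-ene-1,5-diol
Conditions: i-Bu2AlH, CH2Cl2, –78 °C; aq potassium sodium tartrate
Reagents that add atoms: none
Why: The aluminium hydride reduces the conjugated ester in a 1,2-sense to the E-allylic alcohol and leaves isolated alkenes alone; it is placed before epoxidation because hydride and Lewis-acidic aluminium would open the strained epoxide.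

Step 9
Reactants: 14 (2E)-5-[(1S,4E,9R,11S)-4,11-dimethyl-8-methylidenebicyclo[7.2.0]undec-4-en-11-yl]-2-methylpent-2-ene-1,5-diol
Product: 15 (2E)-5-[(1S,4E,9R,11S)-4,11-dimethyl-8-methylidenebicyclo[7.2.0]undec-4-en-11-yl]-5-hydroxy-2-methylpent-2-en-1-yl acetate
Conditions: Ac2O (1.1 equiv), pyridine, CH2Cl2, –20 to 0 °C
Reagents that add atoms: acetic anhydride, CC(=O)OC(C)=O
Why: Acylation without a nucleophilic catalyst distinguishes the primary allylic hydroxyl from the C12 carbinol, which sits next to the quaternary C11 (neopentyl-type hindrance).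

Step 10
Reactants: 15 (2E)-5-[(1S,4E,9R,11S)-4,11-dimethyl-8-methylidenebicyclo[7.2.0]undec-4-en-11-yl]-5-hydroxy-2-methylpent-2-en-1-yl acetate
Product: 16 (2E)-5-[(1S,4S,5S,9R,11S)-4,5-epoxy-4,11-dimethyl-8-methylidenebicyclo[7.2.0]undecan-11-yl]-5-hydroxy-2-methylpent-2-en-1-yl acetate
Conditions: mCPBA (1.05 equiv), NaHCO3, CH2Cl2, –20 °C
Reagents that add atoms: 3-chloroperoxybenzoic acid, OOC(=O)c1cccc(Cl)c1
Why: Prilezhaev epoxidation: the strained E-trisubstituted ring alkene is by far the most reactive double bond (the tail alkene is deactivated by its allylic acetate, the exocyclic methylene is only 1,1-disubstituted). The peracid should attack the exposed outer face of the dominant ring B conformers, as in the epoxidation of β-caryophyllene, giving the (4S,5S) trans-epoxide; the minor face isomer is removed by chromatography.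

Step 11
Reactants: 16 (2E)-5-[(1S,4S,5S,9R,11S)-4,5-epoxy-4,11-dimethyl-8-methylidenebicyclo[7.2.0]undecan-11-yl]-5-hydroxy-2-methylpent-2-en-1-yl acetate
Product: 17 (2E)-5-[(1S,4S,5S,9R,11S)-4,5-epoxy-4,11-dimethyl-8-methylidenebicyclo[7.2.0]undecan-11-yl]-2-methyl-5-oxopent-2-en-1-yl acetate
Conditions: DMP (triacetoxyperiodinane), NaHCO3, CH2Cl2, 0 °C to rt
Reagents that add atoms: none
Why: The buffered periodinane oxidizes the hindered secondary alcohol under neutral conditions, so the β,γ-double bond stays out of conjugation and epoxide and acetate are untouched; both C12 epimers give the same ketone.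

Step 12
Reactants: 17 (2E)-5-[(1S,4S,5S,9R,11S)-4,5-epoxy-4,11-dimethyl-8-methylidenebicyclo[7.2.0]undecan-11-yl]-2-methyl-5-oxopent-2-en-1-yl acetate
Product: 18 (3E)-5-[(1S,4S,5S,9R,11S)-4,5-epoxy-4,11-dimethyl-8-methylidenebicyclo[7.2.0]undecan-11-yl]-2-hydroperoxy-2-methyl-5-oxopent-3-en-1-yl acetate (both C15 epimers)
Conditions: O2, tetraphenylporphyrin (cat.), visible light, CH2Cl2, –20 °C
Reagents that add atoms: dioxygen, O=O
Why: Schenck ene reaction: singlet oxygen attacks the trisubstituted tail alkene on its more substituted side (cis effect), abstracts a C13 hydrogen activated by the ketone and delivers oxygen to C15, giving the tertiary allylic hydroperoxide and the conjugated E-enone, the usual course with β,γ-unsaturated ketones. The exocyclic methylene should react far more slowly; C15 is formed without facial control, so 18 is a pair of C15 epimers that are separated after ring closure.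

Step 13
Reactants: 18 (3E)-5-[(1S,4S,5S,9R,11S)-4,5-epoxy-4,11-dimethyl-8-methylidenebicyclo[7.2.0]undecan-11-yl]-2-hydroperoxy-2-methyl-5-oxopent-3-en-1-yl acetate
Product: 20 [(3R,6R)-6-[(1S,4S,5S,9R,11S)-4,5-epoxy-4,11-dimethyl-8-methylidenebicyclo[7.2.0]undecan-11-yl]-6-hydroxy-3-methyl-3,6-dihydro-1,2-dioxin-3-yl]methyl acetate, via Z-hydroperoxy enone 19 (not isolated)
Conditions: hν (350 nm), MeCN, rt; preparative HPLC
Reagents that add atoms: none
Why: Direct irradiation of the enone equilibrates E and Z isomers; only Z isomer 19 can add its hydroperoxy group to the ketone (6-exo-trig hemiketalization), and the cyclic peroxy hemiketal no longer absorbs, so the mixture should drain into ring D. C12 settles as the favoured anomer by ring–chain equilibration, and the (12R,15R) compound 20 is separated from its C15 epimer by HPLC.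

## Compound list

1 | (2E,6E)-farnesyl acetate | CC(C)=CCC/C(C)=C/CC/C(C)=C/COC(C)=O | starting material
2 | (2E,6E,10E)-12-hydroxy-3,7,11-trimethyldodeca-2,6,10-trien-1-yl acetate | OC/C(C)=C/CC/C(C)=C/CC/C(C)=C/COC(C)=O | intermediate (not isolated)
3 | (2E,6E,10E)-3,7,11-trimethyl-12-oxododeca-2,6,10-trien-1-yl acetate | O=C/C(C)=C/CC/C(C)=C/CC/C(C)=C/COC(C)=O | intermediate
4 | methyl tiglate, methyl (2E)-2-methylbut-2-enoate | C/C=C(\C)C(=O)OC | starting material
5 | lithium 1-methoxy-2-methylbuta-1,3-dien-1-olate | C=CC(C)=C(OC)[O-].[Li+] | intermediate (not isolated)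
6 | tert-butyl[(1-methoxy-2-methylbuta-1,3-dien-1-yl)oxy]dimethylsilane | C=CC(C)=C(OC)O[Si](C)(C)C(C)(C)C | intermediate
7 | methyl (2E,6E,10E,14E)-16-acetoxy-5-hydroxy-2,6,10,14-tetramethylhexadeca-2,6,10,14-tetraenoate (racemic) | COC(=O)/C(C)=C/CC(O)/C(C)=C/CC/C(C)=C/CC/C(C)=C/COC(C)=O | intermediate
8 | methyl (2E,6E,10E,14E)-5,16-dihydroxy-2,6,10,14-tetramethylhexadeca-2,6,10,14-tetraenoate (racemic) | COC(=O)/C(C)=C/CC(O)/C(C)=C/CC/C(C)=C/CC/C(C)=C/CO | intermediate
9 | methyl (2E,6E,10E,14E)-5-hydroxy-16-(methanesulfonyloxy)-2,6,10,14-tetramethylhexadeca-2,6,10,14-tetraenoate | COC(=O)/C(C)=C/CC(O)/C(C)=C/CC/C(C)=C/CC/C(C)=C/COS(C)(=O)=O | intermediate (not isolated)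
10 | methyl (2E,6E,10E,14E)-16-chloro-5-hydroxy-2,6,10,14-tetramethylhexadeca-2,6,10,14-tetraenoate (racemic) | COC(=O)/C(C)=C/CC(O)/C(C)=C/CC/C(C)=C/CC/C(C)=C/CCl | intermediate
11 | tris(tetrabutylammonium) hydrogen diphosphate | CCCC[N+](CCCC)(CCCC)CCCC.CCCC[N+](CCCC)(CCCC)CCCC.CCCC[N+](CCCC)(CCCC)CCCC.O=P([O-])(O)OP(=O)([O-])[O-] | starting material
12 | methyl (2E,6E,10E,14E)-16-(diphosphooxy)-5-hydroxy-2,6,10,14-tetramethylhexadeca-2,6,10,14-tetraenoate (racemic; drawn as the free acid) | COC(=O)/C(C)=C/CC(O)/C(C)=C/CC/C(C)=C/CC/C(C)=C/COP(=O)(O)OP(=O)(O)O | intermediate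
13 | methyl (2E)-5-[(1S,4E,9R,11S)-4,11-dimethyl-8-methylidenebicyclo[7.2.0]undec-4-en-11-yl]-5-hydroxy-2-methylpent-2-enoate (C12 epimers) | C=C1CC/C=C(\C)CC[C@H]2[C@H]1C[C@]2(C)C(O)C/C=C(\C)C(=O)OC | intermediate
14 | (2E)-5-[(1S,4E,9R,11S)-4,11-dimethyl-8-methylidenebicyclo[7.2.0]undec-4-en-11-yl]-2-methylpent-2-ene-1,5-diol (C12 epimers) | C=C1CC/C=C(\C)CC[C@H]2[C@H]1C[C@]2(C)C(O)C/C=C(\C)CO | intermediate
15 | (2E)-5-[(1S,4E,9R,11S)-4,11-dimethyl-8-methylidenebicyclo[7.2.0]undec-4-en-11-yl]-5-hydroxy-2-methylpent-2-en-1-yl acetate (C12 epimers) | C=C1CC/C=C(\C)CC[C@H]2[C@H]1C[C@]2(C)C(O)C/C=C(\C)COC(C)=O | intermediate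
16 | (2E)-5-[(1S,4S,5S,9R,11S)-4,5-epoxy-4,11-dimethyl-8-methylidenebicyclo[7.2.0]undecan-11-yl]-5-hydroxy-2-methylpent-2-en-1-yl acetate (C12 epimers) | C=C1CC[C@@H]2O[C@@]2(C)CC[C@H]2[C@H]1C[C@]2(C)C(O)C/C=C(\C)COC(C)=O | intermediate
17 | (2E)-5-[(1S,4S,5S,9R,11S)-4,5-epoxy-4,11-dimethyl-8-methylidenebicyclo[7.2.0]undecan-11-yl]-2-methyl-5-oxopent-2-en-1-yl acetate | C=C1CC[C@@H]2O[C@@]2(C)CC[C@H]2[C@H]1C[C@]2(C)C(=O)C/C=C(\C)COC(C)=O | intermediate
18 | (3E)-5-[(1S,4S,5S,9R,11S)-4,5-epoxy-4,11-dimethyl-8-methylidenebicyclo[7.2.0]undecan-11-yl]-2-hydroperoxy-2-methyl-5-oxopent-3-en-1-yl acetate (C15 epimers) | C=C1CC[C@@H]2O[C@@]2(C)CC[C@H]2[C@H]1C[C@]2(C)C(=O)/C=C/C(C)(COC(C)=O)OO | intermediate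
19 | (3Z)-5-[(1S,4S,5S,9R,11S)-4,5-epoxy-4,11-dimethyl-8-methylidenebicyclo[7.2.0]undecan-11-yl]-2-hydroperoxy-2-methyl-5-oxopent-3-en-1-yl acetate (C15 epimers) | C=C1CC[C@@H]2O[C@@]2(C)CC[C@H]2[C@H]1C[C@]2(C)C(=O)/C=C\C(C)(COC(C)=O)OO | intermediate (not isolated)
20 | [(3R,6R)-6-[(1S,4S,5S,9R,11S)-4,5-epoxy-4,11-dimethyl-8-methylidenebicyclo[7.2.0]undecan-11-yl]-6-hydroxy-3-methyl-3,6-dihydro-1,2-dioxin-3-yl]methyl acetate | C=C1CC[C@@H]2O[C@@]2(C)CC[C@H]2[C@H]1C[C@]2(C)[C@@]1(O)C=C[C@](C)(COC(C)=O)OO1 | target

## Step count and risks

Total: 13 steps. Longest linear sequence: 12 steps (steps 1 and 3–13 from 1).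

**Step 7 (key step).** Turnover may fail, or the cascade may be diverted: early deprotonation to a humulene-type macrocycle, trapping of a cation by the C12 hydroxyl or a hydride shift from the carbinol carbon, discrimination between the carbinol enantiomers, or folding in the mirror-image sense. The cause would be an active site shaped for a hydrocarbon chain.

Fallback: the cyclization is moved to the C15 homologue, where cyclases of this type exist, and the tail is attached afterwards; it sets out from 3 and returns at 13. Aldehyde 3 is deacetylated (K2CO3, MeOH) to (2E,6E,10E)-12-hydroxy-2,6,10-trimethyldodeca-2,6,10-trienal F1. N-Chlorosuccinimide and Me2S give (2E,6E,10E)-12-chloro-2,6,10-trimethyldodeca-2,6,10-trienal F2. Displacement with 11 gives (2E,6E,10E)-3,7,11-trimethyl-12-oxododeca-2,6,10-trien-1-yl diphosphate F3, and NaBH4 in aqueous methanol reduces this to (2E,6E,10E)-12-hydroxy-3,7,11-trimethyldodeca-2,6,10-trien-1-yl diphosphate F4. A sesquiterpene cyclase of the β-caryophyllene family with the (1S,9R) fold converts F4 into [(1S,4E,9R,11S)-4,11-dimethyl-8-methylidenebicyclo[7.2.0]undec-4-en-11-yl]methanol F5. Periodinane oxidation gives (1S,4E,9R,11S)-4,11-dimethyl-8-methylidenebicyclo[7.2.0]undec-4-ene-11-carbaldehyde F6, and the vinylogous aldol reaction of step 3 with 6 delivers 13.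

**Step 12.** Hydrogen abstraction may leak to the C15 methyl (secondary hydroperoxide), the exocyclic methylene may be oxygenated in competition because the tail alkene is deactivated by acetate and ketone, and the absence of facial control at C15 costs half the material.

Fallback: ring D is closed by cycloaddition instead of ene reaction; it sets out from 17 and returns at 20. Soft enolization of 17 (t-BuMe2SiOTf, Et3N, –78 °C) gives 5-[(1S,4S,5S,9R,11S)-4,5-epoxy-4,11-dimethyl-8-methylidenebicyclo[7.2.0]undecan-11-yl]-5-(tert-butyldimethylsilyloxy)-2-methylpenta-2,4-dien-1-yl acetate F7. This electron-rich diene should outpace the exocyclic methylene towards singlet oxygen and give by [4+2] addition the cyclic silyl peroxy ketal [6-(tert-butyldimethylsilyloxy)-6-[(1S,4S,5S,9R,11S)-4,5-epoxy-4,11-dimethyl-8-methylidenebicyclo[7.2.0]undecan-11-yl]-3-methyl-3,6-dihydro-1,2-dioxin-3-yl]methyl acetate F8. Buffered fluoride (Bu4NF, AcOH) then frees 20 and its C15 epimer. This route also avoids the photoisomerization.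

**Step 13.** Irradiation may cleave the O–O bond or start radical decomposition, the excited ketone may abstract a γ-hydrogen from the ring, and ring closure may be too slow to drain the Z isomer.

Fallback: the peroxide is masked before the alkene is isomerized; it sets out from 18 and returns at 19. Et3SiCl and imidazole give (3E)-5-[(1S,4S,5S,9R,11S)-4,5-epoxy-4,11-dimethyl-8-methylidenebicyclo[7.2.0]undecan-11-yl]-2-methyl-5-oxo-2-(triethylsilylperoxy)pent-3-en-1-yl acetate F9. Visible-light triplet sensitization (thioxanthen-9-one, 405 nm) gives the photostationary mixture containing the (3Z) isomer F10. Bu4NF with AcOH removes the silyl group to give 19, which closes to 20.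

**Step 5.** Site selectivity may be lost by sulfonylation or ionization at the secondary allylic C12 carbinol, or by allylic transposition.

Fallback: the carbinol is protected through the diphosphate synthesis; it sets out from 7 and returns at 12. t-BuMe2SiCl and imidazole give methyl (2E,6E,10E,14E)-16-acetoxy-5-(tert-butyldimethylsilyloxy)-2,6,10,14-tetramethylhexadeca-2,6,10,14-tetraenoate F11. K2CO3 in MeOH gives the 16-hydroxy compound F12, N-chlorosuccinimide and Me2S the 16-chloro compound F13, and 11 the silylated diphosphate F14. Bu4NF then gives 12.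

## Further compounds

F1 | step 7 | (2E,6E,10E)-12-hydroxy-2,6,10-trimethyldodeca-2,6,10-trienal | O=C/C(C)=C/CC/C(C)=C/CC/C(C)=C/CO
F2 | step 7 | (2E,6E,10E)-12-chloro-2,6,10-trimethyldodeca-2,6,10-trienal | O=C/C(C)=C/CC/C(C)=C/CC/C(C)=C/CCl
F3 | step 7 | (2E,6E,10E)-3,7,11-trimethyl-12-oxododeca-2,6,10-trien-1-yl diphosphate | O=C/C(C)=C/CC/C(C)=C/CC/C(C)=C/COP(=O)(O)OP(=O)(O)O
F4 | step 7 | (2E,6E,10E)-12-hydroxy-3,7,11-trimethyldodeca-2,6,10-trien-1-yl diphosphate | OC/C(C)=C/CC/C(C)=C/CC/C(C)=C/COP(=O)(O)OP(=O)(O)O
F5 | step 7 | [(1S,4E,9R,11S)-4,11-dimethyl-8-methylidenebicyclo[7.2.0]undec-4-en-11-yl]methanol | C=C1CC/C=C(\C)CC[C@H]2[C@H]1C[C@]2(C)CO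
F6 | step 7 | (1S,4E,9R,11S)-4,11-dimethyl-8-methylidenebicyclo[7.2.0]undec-4-ene-11-carbaldehyde | C=C1CC/C=C(\C)CC[C@H]2[C@H]1C[C@]2(C)C=O
F7 | step 12 | 5-[(1S,4S,5S,9R,11S)-4,5-epoxy-4,11-dimethyl-8-methylidenebicyclo[7.2.0]undecan-11-yl]-5-(tert-butyldimethylsilyloxy)-2-methylpenta-2,4-dien-1-yl acetate | C=C1CC[C@@H]2O[C@@]2(C)CC[C@H]2[C@H]1C[C@]2(C)C(O[Si](C)(C)C(C)(C)C)=C/C=C(\C)COC(C)=O
F8 | step 12 | [6-(tert-butyldimethylsilyloxy)-6-[(1S,4S,5S,9R,11S)-4,5-epoxy-4,11-dimethyl-8-methylidenebicyclo[7.2.0]undecan-11-yl]-3-methyl-3,6-dihydro-1,2-dioxin-3-yl]methyl acetate | C=C1CC[C@@H]2O[C@@]2(C)CC[C@H]2[C@H]1C[C@]2(C)C1(O[Si](C)(C)C(C)(C)C)C=CC(C)(COC(C)=O)OO1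
F9 | step 13 | (3E)-5-[(1S,4S,5S,9R,11S)-4,5-epoxy-4,11-dimethyl-8-methylidenebicyclo[7.2.0]undecan-11-yl]-2-methyl-5-oxo-2-(triethylsilylperoxy)pent-3-en-1-yl acetate | C=C1CC[C@@H]2O[C@@]2(C)CC[C@H]2[C@H]1C[C@]2(C)C(=O)/C=C/C(C)(COC(C)=O)OO[Si](CC)(CC)CC
F10 | step 13 | (3Z)-5-[(1S,4S,5S,9R,11S)-4,5-epoxy-4,11-dimethyl-8-methylidenebicyclo[7.2.0]undecan-11-yl]-2-methyl-5-oxo-2-(triethylsilylperoxy)pent-3-en-1-yl acetate | C=C1CC[C@@H]2O[C@@]2(C)CC[C@H]2[C@H]1C[C@]2(C)C(=O)/C=C\C(C)(COC(C)=O)OO[Si](CC)(CC)CC
F11 | step 5 | methyl (2E,6E,10E,14E)-16-acetoxy-5-(tert-butyldimethylsilyloxy)-2,6,10,14-tetramethylhexadeca-2,6,10,14-tetraenoate | COC(=O)/C(C)=C/CC(O[Si](C)(C)C(C)(C)C)/C(C)=C/CC/C(C)=C/CC/C(C)=C/COC(C)=O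
F12 | step 5 | methyl (2E,6E,10E,14E)-5-(tert-butyldimethylsilyloxy)-16-hydroxy-2,6,10,14-tetramethylhexadeca-2,6,10,14-tetraenoate | COC(=O)/C(C)=C/CC(O[Si](C)(C)C(C)(C)C)/C(C)=C/CC/C(C)=C/CC/C(C)=C/CO
F13 | step 5 | methyl (2E,6E,10E,14E)-5-(tert-butyldimethylsilyloxy)-16-chloro-2,6,10,14-tetramethylhexadeca-2,6,10,14-tetraenoate | COC(=O)/C(C)=C/CC(O[Si](C)(C)C(C)(C)C)/C(C)=C/CC/C(C)=C/CC/C(C)=C/CCl
F14 | step 5 | methyl (2E,6E,10E,14E)-5-(tert-butyldimethylsilyloxy)-16-(diphosphooxy)-2,6,10,14-tetramethylhexadeca-2,6,10,14-tetraenoate | COC(=O)/C(C)=C/CC(O[Si](C)(C)C(C)(C)C)/C(C)=C/CC/C(C)=C/CC/C(C)=C/COP(=O)(O)OP(=O)(O)O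
A1 | alternative 1 | methyl 3-(dimethoxymethyl)-3-methyl-2-[4-(trimethylsilyl)but-3-yn-1-yl]cyclobutane-1-carboxylate | COC(=O)[C@@H]1C[C@](C)(C(OC)OC)[C@H]1CCC#C[Si](C)(C)C
A2 | alternative 1 | 2-diazo-4-(dimethoxymethyl)-4-methyl-3-[4-(trimethylsilyl)but-3-yn-1-yl]cyclopentan-1-one | O=C1C[C@](C)(C(OC)OC)[C@@H](CCC#C[Si](C)(C)C)C1=[N+]=[N-]
A3 | alternative 2 | 2-ethenyl-2-methylcyclobutan-1-one (enantiomer as drawn) | C=C[C@@]1(C)CCC1=O
A4 | alternative 2 | 1-[(2E)-4-(methoxycarbonyloxy)but-2-en-2-yl]cyclopropan-1-ol | COC(=O)OC/C=C(\C)C1(O)CC1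
A5 | alternative 3 | dimethyl 3-acetyl-2-[2-(benzyloxy)ethyl]cyclobutane-1,1-dicarboxylate (2,3-trans) | COC(=O)C1(C(=O)OC)C[C@@H](C(C)=O)[C@@H]1CCOCc1ccccc1
A6 | alternative 3 | dimethyl 4-acetyl-5-[2-(benzyloxy)ethyl]pyrrolidine-2,2-dicarboxylate (4,5-trans) | COC(=O)C1(C(=O)OC)C[C@@H](C(C)=O)[C@H](CCOCc2ccccc2)N1
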